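Conventions: Ar = 3,4,5-trimethoxyphenyl. The tetrahydrofuran ring is numbered O1, C2 (Ar), C3, C4, C5 (CH2) in every compound.

## Structural features

The target is one tetrahydrofuran ring carrying a 3,4,5-trimethoxyphenyl group on C2, a hydroxymethyl group on C3 and a 3,4,5-trimethoxybenzoyl group on C4; C5 is an unsubstituted CH2. C2, C3 and C4 are three contiguous stereocentres (2R,3R,4S): aryl and CH2OH are cis, CH2OH and aroyl are trans. C4 is α to a ketone and can be equilibrated, and 3,4-trans is the less crowded arrangement, so this centre can be left to thermodynamics. C2 and C3 cannot be corrected afterwards and their cis relationship is the crowded one; this, with the absolute configuration at C2, is the real difficulty. Fragile points are the benzylic C2–O1 bond next to an electron-rich arene (acid ionisation), the β-alkoxy ketone C4–C5–O1 (base-induced ring opening) and the γ-hydroxy ketone (acyl transfer). The key step exploits two facts: C4 is the α-carbon of an aryl ketone, so it can be the central carbon of a symmetric 1,3-diaryl-1,3-diketone, and C3 bears exactly one carbon, which can arise as an exocyclic methylene from the terminal carbon of an alkyne attached to C2.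

## Logic of the disconnections

16 ⇒ 14. Retrosynthetically the C4–H bond of 16 is exchanged for a second C4–C(=O)Ar bond. Two identical aroyl groups make C4 non-stereogenic and turn it into a 1,3-diketone carbon, which the ring-forming step needs; one stereocentre disappears. The forward step must cleave exactly one C4–C(=O) bond (retro-Claisen, through 15), keep the ring intact and let C4 protonate trans to C3.

14 ⇒ 12. The C3–H bond and the side-chain C–OH bond are removed together, so CH2OH becomes an exocyclic C3=CH2. The configuration at C3 then depends only on which alkene face is attacked, and only the C2 aryl group can bias that, because C4 is quaternary and symmetric. The forward step must put hydrogen on C3 anti to the aryl group and oxygen on the terminal carbon without reducing either ketone; 13 is the borane intermediate.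

12 ⇒ 11 (key). The ring bond C3–C4 is cut. This opens the ring to an acyclic ether in which C4 is a diketone C–H carbon and C3 the internal carbon of a terminal alkyne, so the molecule can be assembled from two halves through oxygen. The forward step must be a 5-exo-dig attack through carbon, must not ionise the benzylic propargylic C2–O1 bond and must not eliminate the alkoxide from C5.

11 ⇒ 9 + 10 (from 5). The ether bond O1–C5 is cut, separating the chiral half 9 from the achiral half. Conjugate addition of the alkoxide of 9 to 10 makes this bond without touching C2. Because 10 is too reactive to store, the forward step generates it from 5 in the presence of the alkoxide and must stop at the enolate of 11; this is a deliberate improvement over isolating 10.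

5 ⇒ 3 ⇒ 1 + 2. The C4–C5 bond is cut back to 3 and a one-carbon iminium electrophile (through 4); the C4–C(=O) bond of 3 is cut to 1 and 2. Both are textbook enol and enolate reactions on symmetric, achiral material. The demands are complete aminomethylation before any base is present and a quaternary salt stable enough to handle.

9 ⇒ 6 + 7. The C2–C3 bond between carbinol carbon and alkyne is cut. This is the only step in which a reagent sets absolute configuration; everything later is relayed from C2. The forward step must add the acetylide to the Re face of 6 with high selectivity, and the silyl group of 8 must come off without racemisation.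

## Other disconnections considered

Alternative 1: The cut is C2–C3. The trans-4,5-disubstituted α-diazo-γ-butyrolactone A1, whose ring carbon next to the diazo carbon carries a CH2–O–CH2Ar chain, would be decomposed with Rh2(OAc)4 (divalent rhodium). The carbenoid carbon (future C3) inserts into a benzylic C–H bond of the ether and gives the cis-fused furofuranone A2 with the new aryl group endo.
- In its favour: one step makes the C2–C3 bond and both of its stereocentres, and the endo aryl group is exactly the 2,3-cis relationship of 16. The lactone carbonyl is a masked CH2OH and the lactone carbinol carbon a masked aryl ketone, so no heavy group is discarded. On stereocentres formed in the key step and on atom economy this plan is better than the chosen one.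
- Against it here: the cis ring fusion of A2 places the C3 and C4 branches cis, so after lactone reduction and selective benzylic oxidation C4 must still be epimerised. That rests on the same thermodynamic argument as the chosen plan, so the two are equal on that point.
- Further drawbacks: the absolute configuration must be built into A1 by a separate asymmetric lactone synthesis, and one of its stereocentres is later destroyed by oxidation. Diazo transfer to a lactone needs prior activation. The carbenoid faces two very electron-rich arenes (arene cyclopropanation or ring expansion) and an endo/exo choice.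
- Comparison: the insertion is mechanistically less predictable than a 5-exo-dig enol addition, and the sequence would run to roughly eleven or twelve steps against seven.

Alternative 2: The cut is O1–C5. The vinyl oxirane A3, which a Sharpless asymmetric epoxidation and a silylation would provide, would be treated with Cu(hfacac)2 (divalent copper). The allylic tertiary C3–O bond opens and the oxygen closes on the vinyl terminus, expanding the oxirane to the 2,5-dihydrofuran A4.
- In its favour: C2 comes from a catalytic asymmetric epoxidation with a firmly established facial rule, which is equal to, and arguably more predictable than, the alkynylation used here. The ring expansion is a waste-free isomerisation, which is better atom economy.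
- Against it here: A4 contains only the C2 stereocentre. The trisubstituted C3=C4 alkene must still receive hydrogen at C3 anti to the aryl group and a complete aroyl group at C4, a late carbon–carbon bond on a secondary ring carbon that needs several functional-group steps and an aryl organometallic addition.
- Further drawbacks: A3 is an aryl oxirane with an electron-rich arene, so a Lewis acidic copper salt in hot solvent may ionise the benzylic C2–O bond instead (loss of enantiopurity, rearrangement to a carbonyl compound). A4 is allylic and benzylic at C2 and may isomerise or aromatise.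
- Comparison: after its key step the chosen plan has every carbon of 16 in place, whereas A4 lacks the whole aroyl unit; the count would be twelve steps or more.

Alternative 3: Two bonds are cut, O1–C2 and C4–C5. The enantioenriched trans cyclopropane-1,1-diester A5 would react with monomeric formaldehyde A6 under Sn(OTf)2 (divalent tin). The aldehyde oxygen attacks C2 with inversion as the C2–C4 bond breaks, and the malonate enolate closes on the aldehyde carbon, giving the tetrahydrofuran A7.
- In its favour: the annulation is stereospecific, so the trans cyclopropane translates directly into the 2,3-cis ring without relying on a facial preference. On this point it is better than the chosen plan, which relies on the C2 aryl group to steer a hydroboration. The geminal diester is a removable activating pair just like the second aroyl group, so the two are equal in concept.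
- Against it here: electron-rich aryl donors let such cyclopropanes open reversibly to a benzylic zwitterion under the Lewis acid, which would erode enantiopurity and the inversion. A6 must be used as the monomer, far less convenient than the aryl aldehydes typical of this annulation. A5 needs an enantioselective malonate-carbenoid cyclopropanation or a resolution.
- After the key step the diester must be taken to a single aryl ketone (dealkoxycarbonylation, amide formation, aryllithium addition, desilylation), with C4 again set by equilibration.
- Comparison: about eleven steps; the chosen plan carries the aryl ketone from its first step and needs only one C–C cleavage after ring formation.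

Key step: step 5

Assumption: (R,R)-ProPhenol is taken as the ligand antipode that delivers the alkynyl group to the Re face of aldehyde 6; should the sense be the reverse, (S,S)-ProPhenol is used and nothing else changes.

## Route

Step 1
Reactants: 1 3',4',5'-trimethoxyacetophenone; 2 methyl 3,4,5-trimethoxybenzoate
Product: 3 1,3-bis(3,4,5-trimethoxyphenyl)propane-1,3-dione
Conditions: NaH (2.5 equiv), THF, reflux; then aq HCl
Reagents that add atoms: none
Why: Crossed Claisen condensation: the sodium enolate of 1 acylates on the non-enolisable ester 2, and deprotonation of the product diketone by the second equivalent of base drives the equilibrium; 3 is obtained as its enol after acidification.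

Step 2
Reactants: 3 1,3-bis(3,4,5-trimethoxyphenyl)propane-1,3-dione
Product: 5 N,N,N-trimethyl-3-oxo-2-(3,4,5-trimethoxybenzoyl)-3-(3,4,5-trimethoxyphenyl)propan-1-aminium iodide, via Mannich base 4 (not isolated)
Conditions: Me2N=CH2+ I− (1.1 equiv), CH2Cl2, rt; cold aq NaHCO3 wash; then MeI (5 equiv), acetone, 0 °C to rt, filtration
Reagents that add atoms: N,N-dimethylmethyleneiminium iodide, SMILES C=[N+](C)C.[I-]; iodomethane, SMILES CI
Why: Mannich reaction of the strongly enolised diketone with the preformed iminium salt gives 4 as its hydroiodide under non-basic conditions, so no free 10 can meet unreacted 3; Menshutkin methylation then turns the amine into a neutral leaving group (NMe3), and the salt 5 precipitates, which keeps it away from base until step 4.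

Step 3
Reactants: 6 3,4,5-trimethoxybenzaldehyde; 7 trimethylsilylacetylene
Product: 9 (R)-1-(3,4,5-trimethoxyphenyl)prop-2-yn-1-ol, via silyl carbinol 8 (not isolated)
Conditions: 7 (3 equiv), Me2Zn (3 equiv), (R,R)-ProPhenol (10 mol %), Ph3P=O (20 mol %), toluene, 4 °C; aq NH4Cl; then K2CO3 (0.2 equiv), MeOH, rt
Reagents that add atoms: none
Why: Zinc–ProPhenol catalysed enantioselective alkynylation of an aryl aldehyde: the dinuclear zinc complex binds the aldehyde and delivers the zinc acetylide to its Re face, which sets C2 (8 is S only because silicon raises the alkynyl priority; its geometry is that of (R)-9); methanolysis of the C–Si bond with K2CO3 then frees the terminal alkyne without touching the carbinol centre.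

Step 4
Reactants: 9 (R)-1-(3,4,5-trimethoxyphenyl)prop-2-yn-1-ol; 5 N,N,N-trimethyl-3-oxo-2-(3,4,5-trimethoxybenzoyl)-3-(3,4,5-trimethoxyphenyl)propan-1-aminium iodide
Product: 11 2-({[(1R)-1-(3,4,5-trimethoxyphenyl)prop-2-yn-1-yl]oxy}methyl)-1,3-bis(3,4,5-trimethoxyphenyl)propane-1,3-dione, via methylene diketone 10 (not isolated)
Conditions: 9 (1.1 equiv), NaH (2.1 equiv), THF, 0 °C; then 5 (1.0 equiv) in portions, −30 to 0 °C; AcOH, −30 °C
Reagents that add atoms: none
Why: Base-induced E1cB loss of NMe3 from 5 releases 10 slowly in the presence of an excess of the sodium alkoxide of 9, and oxa-Michael addition to the unhindered methylene terminus gives the stabilised diketonate of 11, a thermodynamic sink that is protonated cold; the carbinol C–O bond is never broken, so C2 keeps its configuration.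

Step 5
Reactants: 11 2-({[(1R)-1-(3,4,5-trimethoxyphenyl)prop-2-yn-1-yl]oxy}methyl)-1,3-bis(3,4,5-trimethoxyphenyl)propane-1,3-dione
Product: 12 (2S)-3-methylene-4,4-bis(3,4,5-trimethoxybenzoyl)-2-(3,4,5-trimethoxyphenyl)tetrahydrofuran
Conditions: Ph3PAuCl (5 mol %), AgOTf (5 mol %), dry CH2Cl2, 4 Å molecular sieves, rt
Reagents that add atoms: none
Why: This is a Conia-ene cycloisomerisation catalysed by cationic monovalent gold; the closest known reaction type is the gold-catalysed 5-exo-dig addition of β-keto esters and 1,3-diketones to tethered terminal alkynes, together with carbocyclisations of propargyl ether adducts of alkylidene 1,3-dicarbonyls to 3-methylenetetrahydrofurans. Ph3PAu+ (from Ph3PAuCl and AgOTf) binds the alkyne, the enol of the diketone attacks the internal alkyne carbon anti to gold, and protodeauration of the vinylgold species leaves the exocyclic methylene. The single ring is closed 5-exo-dig through carbon (C4–C5–O1–C2–C3), forming C3–C4; attack through the enol oxygen would need a seven-membered ring and is not expected. No stereocentre is created: the two aroyl groups are identical, so C4 is not stereogenic, and C2 is a spectator whose descriptor changes from R to S only because C3 now outranks the aryl group. The step needs carbon rather than oxygen attack, no ionisation of the benzylic propargylic C2–O1 bond and no β-elimination of the alkoxide from the enol. The three-atom tether, the neutral medium and room temperature should secure these. The low enol content of a 2-substituted diaryl diketone may slow the reaction, which is why the catalyst loading is higher than usual for β-keto esters.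

Step 6
Reactants: 12 (2S)-3-methylene-4,4-bis(3,4,5-trimethoxybenzoyl)-2-(3,4,5-trimethoxyphenyl)tetrahydrofuran
Product: 14 (2R,3R)-3-(hydroxymethyl)-4,4-bis(3,4,5-trimethoxybenzoyl)-2-(3,4,5-trimethoxyphenyl)tetrahydrofuran, via alkylborane 13 (not isolated)
Conditions: 9-BBN (1.5 equiv), THF, 0 °C to rt; then NaBO3·4H2O, THF/H2O, rt
Reagents that add atoms: sodium perborate tetrahydrate NaBO3·4H2O (supplies the hydroxyl oxygen), SMILES [Na+].[Na+].O[B-]1(O)OO[B-](O)(O)OO1; 9-BBN (supplies boron and the bicyclic unit of 13 only), SMILES B1C2CCCC1CCC2
Why: Hydroboration–oxidation: 9-BBN places boron on the terminal carbon of the 1,1-disubstituted alkene and hydrogen on C3 through a four-centre transition state on the face opposite the C2 aryl group (the only bias, since C4 is quaternary and symmetric), which sets C3 with CH2OH cis to aryl; hindered electron-rich aryl ketones should be reduced far more slowly by 9-BBN than such an alkene is hydroborated, and NaBO3 oxidises the C–B bond with retention under mild conditions.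

Step 7
Reactants: 14 (2R,3R)-3-(hydroxymethyl)-4,4-bis(3,4,5-trimethoxybenzoyl)-2-(3,4,5-trimethoxyphenyl)tetrahydrofuran
Product: 16 (2R,3R,4S)-3-(hydroxymethyl)-4-(3,4,5-trimethoxybenzoyl)-2-(3,4,5-trimethoxyphenyl)tetrahydrofuran, via benzoate ester 15 (not isolated)
Conditions: K2CO3 (2 equiv), MeOH, rt to 40 °C
Reagents that add atoms: none
Why: Retro-Claisen cleavage of a non-enolisable 1,3-diketone: the primary alkoxide adds to the cis aroyl carbonyl and the cyclic adduct fragments to ester 15 and the C4 enolate (direct methoxide attack would lead to the same products), methanolysis then frees the alcohol, and reversible enolisation at C4 lets the remaining aroyl group settle trans to CH2OH, the less crowded arrangement; C2 and C3 bear no acidic hydrogen and are untouched.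

## Compound list

1 | 3',4',5'-trimethoxyacetophenone | CC(=O)c1cc(OC)c(OC)c(OC)c1 | starting material
2 | methyl 3,4,5-trimethoxybenzoate | COC(=O)c1cc(OC)c(OC)c(OC)c1 | starting material
3 | 1,3-bis(3,4,5-trimethoxyphenyl)propane-1,3-dione | O=C(CC(=O)c1cc(OC)c(OC)c(OC)c1)c1cc(OC)c(OC)c(OC)c1 | intermediate
4 | 2-[(dimethylamino)methyl]-1,3-bis(3,4,5-trimethoxyphenyl)propane-1,3-dione (formed as its hydroiodide) | CN(C)CC(C(=O)c1cc(OC)c(OC)c(OC)c1)C(=O)c1cc(OC)c(OC)c(OC)c1 | intermediate
5 | N,N,N-trimethyl-3-oxo-2-(3,4,5-trimethoxybenzoyl)-3-(3,4,5-trimethoxyphenyl)propan-1-aminium iodide | C[N+](C)(C)CC(C(=O)c1cc(OC)c(OC)c(OC)c1)C(=O)c1cc(OC)c(OC)c(OC)c1.[I-] | intermediate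
6 | 3,4,5-trimethoxybenzaldehyde | COc1cc(C=O)cc(OC)c1OC | starting material
7 | trimethylsilylacetylene | C#C[Si](C)(C)C | starting material
8 | (S)-3-(trimethylsilyl)-1-(3,4,5-trimethoxyphenyl)prop-2-yn-1-ol | C[Si](C)(C)C#C[C@@H](O)c1cc(OC)c(OC)c(OC)c1 | intermediate
9 | (R)-1-(3,4,5-trimethoxyphenyl)prop-2-yn-1-ol | C#C[C@@H](O)c1cc(OC)c(OC)c(OC)c1 | intermediate
10 | 2-methylene-1,3-bis(3,4,5-trimethoxyphenyl)propane-1,3-dione | C=C(C(=O)c1cc(OC)c(OC)c(OC)c1)C(=O)c1cc(OC)c(OC)c(OC)c1 | intermediate
11 | 2-({[(1R)-1-(3,4,5-trimethoxyphenyl)prop-2-yn-1-yl]oxy}methyl)-1,3-bis(3,4,5-trimethoxyphenyl)propane-1,3-dione | C#C[C@H](c1cc(OC)c(OC)c(OC)c1)OCC(C(=O)c1cc(OC)c(OC)c(OC)c1)C(=O)c1cc(OC)c(OC)c(OC)c1 | intermediate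
12 | (2S)-3-methylene-4,4-bis(3,4,5-trimethoxybenzoyl)-2-(3,4,5-trimethoxyphenyl)tetrahydrofuran (same geometry at C2 as 11) | C=C1[C@H](c2cc(OC)c(OC)c(OC)c2)OCC1(C(=O)c1cc(OC)c(OC)c(OC)c1)C(=O)c1cc(OC)c(OC)c(OC)c1 | intermediate
13 | 9-{[(2R,3S)-4,4-bis(3,4,5-trimethoxybenzoyl)-2-(3,4,5-trimethoxyphenyl)tetrahydrofuran-3-yl]methyl}-9-borabicyclo[3.3.1]nonane (aryl and CH2B cis) | C1CCC2CCCC1B2C[C@@H]1[C@H](c2cc(OC)c(OC)c(OC)c2)OCC1(C(=O)c1cc(OC)c(OC)c(OC)c1)C(=O)c1cc(OC)c(OC)c(OC)c1 | intermediate
14 | (2R,3R)-3-(hydroxymethyl)-4,4-bis(3,4,5-trimethoxybenzoyl)-2-(3,4,5-trimethoxyphenyl)tetrahydrofuran (aryl and CH2OH cis) | OC[C@@H]1[C@H](c2cc(OC)c(OC)c(OC)c2)OCC1(C(=O)c1cc(OC)c(OC)c(OC)c1)C(=O)c1cc(OC)c(OC)c(OC)c1 | intermediate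
15 | [(2R,3R,4S)-4-(3,4,5-trimethoxybenzoyl)-2-(3,4,5-trimethoxyphenyl)tetrahydrofuran-3-yl]methyl 3,4,5-trimethoxybenzoate | COc1cc(C(=O)[C@@H]2CO[C@@H](c3cc(OC)c(OC)c(OC)c3)[C@H]2COC(=O)c2cc(OC)c(OC)c(OC)c2)cc(OC)c1OC | intermediate
16 | (2R,3R,4S)-3-(hydroxymethyl)-4-(3,4,5-trimethoxybenzoyl)-2-(3,4,5-trimethoxyphenyl)tetrahydrofuran (CNP0148560.2; 2,3-cis, 3,4-trans) | COc1cc(C(=O)[C@@H]2CO[C@@H](c3cc(OC)c(OC)c(OC)c3)[C@H]2CO)cc(OC)c1OC | target

## Step count and least certain steps

Total step count: 7. Longest linear sequence: 6 steps (steps 1, 2, 4, 5, 6, 7; 1 → 3 → 5 → 11 → 12 → 14 → 16). The branch 6 + 7 → 9 is one step.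

Step 5 (key step). Slow enolisation of the 2-substituted diaryl diketone may let side processes win: hydration of the gold-activated alkyne by adventitious water, β-elimination of the propargylic alkoxide from the enol, or acid-induced ionisation at the benzylic C2–O1 bond with loss of configuration. A more electrophilic catalyst ((p-CF3C6H4)3PAuCl with AgSbF6) or 40 °C in ClCH2CH2Cl would be tried first. Fallback, from 11 back to 12: the nucleophile is fixed beforehand by O-silylation (tBuMe2SiOTf, Et3N, CH2Cl2, −78 °C) to the tert-butyldimethylsilyl enol ether F1. F1 is then cyclised onto the alkyne with Ph3PAuCl/AgBF4 in CH2Cl2/H2O (10:1) at rt, the known 5-exo-dig carbocyclisation of silyl enol ethers under monovalent gold, in which water takes up the silyl group and supplies the proton.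

Step 4. Self-reaction of the released acceptor (hetero-Diels–Alder dimerisation, or Michael addition of the product enolate) may outrun capture by the alkoxide, and the addition may reverse during the quench. Fallback, from 9 back to 11: the ether is built before the diketone. 1-(3,4,5-Trimethoxyphenyl)prop-2-en-1-one F2 is made from commercial 3,4,5-trimethoxybenzoyl chloride and tributyl(vinyl)stannane with PdCl2(PPh3)2 (Stille acylation). F2 takes up 9 under PMe3 catalysis (phosphine-catalysed oxa-Michael addition) to give the β-alkoxy ketone F3. The lithium enolate of F3 (LiN(SiMe3)2, toluene, −78 °C) is C-acylated with 3,4,5-trimethoxybenzoyl chloride (half an equivalent, unreacted F3 being recycled) to give 11.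

Step 6. Competing reduction of the aryl ketones by the dialkylborane, or an insufficient facial preference at the exocyclic alkene. Fallback, from 12 back to 14: the mechanism and the borane are both changed. Pinacolborane does not reduce ketones on its own and is added under RhCl(PPh3)3 catalysis; rhodium hydride insertion from the face anti to the aryl group gives the primary pinacol boronate F4. Oxidation of F4 with NaBO3·4H2O gives 14.

Step 7. Stalling at the acyl-transfer ester stage (slow methanolysis of a hindered, electron-rich benzoate), incomplete equilibration at C4, or ring opening by β-elimination of O1 from the C4 enolate. Fallback, from 14 back to 16: the hydroxyl is masked first (tBuMe2SiCl, imidazole, CH2Cl2) as the silyl ether F5, so that no internal alkoxide exists. F5 is cleaved by intermolecular retro-Claisen reaction with NaOMe in MeOH at 0 °C to rt, which gives the C4-equilibrated silyl ether F6 of the target. Bu4NF buffered with AcOH in THF then gives 16.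

Step 2. Premature elimination during quaternisation (unreacted amine acting as base on the acidic C–H of the salt) would release the acceptor with nothing to trap it, followed by oligomerisation. Fallback, from 3 back to 11 (through 10 in the flask of step 4): thiomethylation of 3 with aqueous formaldehyde and thiophenol (cat. Et3N, EtOH, rt) gives the sulfide F7. Oxidation of F7 with mCPBA (2.2 equiv, CH2Cl2, 0 °C) gives the crystalline sulfone F8. F8 has no basic site and takes the place of 5 in step 4, where the base expels benzenesulfinate by E1cB elimination.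

## Further compounds

F1 | step 5 | (2Z)-3-[(tert-butyldimethylsilyl)oxy]-2-({[(1R)-1-(3,4,5-trimethoxyphenyl)prop-2-yn-1-yl]oxy}methyl)-1,3-bis(3,4,5-trimethoxyphenyl)prop-2-en-1-one (either alkene geometry serves) | C#C[C@H](c1cc(OC)c(OC)c(OC)c1)OC/C(C(=O)c1cc(OC)c(OC)c(OC)c1)=C(/O[Si](C)(C)C(C)(C)C)c1cc(OC)c(OC)c(OC)c1
F2 | step 4 | 1-(3,4,5-trimethoxyphenyl)prop-2-en-1-one | C=CC(=O)c1cc(OC)c(OC)c(OC)c1
F3 | step 4 | 3-{[(1R)-1-(3,4,5-trimethoxyphenyl)prop-2-yn-1-yl]oxy}-1-(3,4,5-trimethoxyphenyl)propan-1-one | C#C[C@H](c1cc(OC)c(OC)c(OC)c1)OCCC(=O)c1cc(OC)c(OC)c(OC)c1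
F4 | step 6 | 2-{[(2R,3S)-4,4-bis(3,4,5-trimethoxybenzoyl)-2-(3,4,5-trimethoxyphenyl)tetrahydrofuran-3-yl]methyl}-4,4,5,5-tetramethyl-1,3,2-dioxaborolane (aryl and CH2B cis) | CC1(C)OB(C[C@@H]2[C@H](c3cc(OC)c(OC)c(OC)c3)OCC2(C(=O)c2cc(OC)c(OC)c(OC)c2)C(=O)c2cc(OC)c(OC)c(OC)c2)OC1(C)C
F5 | step 7 | (2R,3R)-3-{[(tert-butyldimethylsilyl)oxy]methyl}-4,4-bis(3,4,5-trimethoxybenzoyl)-2-(3,4,5-trimethoxyphenyl)tetrahydrofuran | CC(C)(C)[Si](C)(C)OC[C@@H]1[C@H](c2cc(OC)c(OC)c(OC)c2)OCC1(C(=O)c1cc(OC)c(OC)c(OC)c1)C(=O)c1cc(OC)c(OC)c(OC)c1
F6 | step 7 | (2R,3R,4S)-3-{[(tert-butyldimethylsilyl)oxy]methyl}-4-(3,4,5-trimethoxybenzoyl)-2-(3,4,5-trimethoxyphenyl)tetrahydrofuran | COc1cc(C(=O)[C@@H]2CO[C@@H](c3cc(OC)c(OC)c(OC)c3)[C@H]2CO[Si](C)(C)C(C)(C)C)cc(OC)c1OC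
F7 | step 2 | 2-[(phenylsulfanyl)methyl]-1,3-bis(3,4,5-trimethoxyphenyl)propane-1,3-dione | O=C(c1cc(OC)c(OC)c(OC)c1)C(CSc1ccccc1)C(=O)c1cc(OC)c(OC)c(OC)c1
F8 | step 2 | 2-[(phenylsulfonyl)methyl]-1,3-bis(3,4,5-trimethoxyphenyl)propane-1,3-dione | O=C(c1cc(OC)c(OC)c(OC)c1)C(CS(=O)(=O)c1ccccc1)C(=O)c1cc(OC)c(OC)c(OC)c1
A1 | alternative 1 | trans-3-diazo-4-{[(3,4,5-trimethoxybenzyl)oxy]methyl}-5-(3,4,5-trimethoxyphenyl)dihydrofuran-2(3H)-one | O=C1O[C@H](c2cc(OC)c(OC)c(OC)c2)[C@@H](COCc2cc(OC)c(OC)c(OC)c2)C1=[N+]=[N-]
A2 | alternative 1 | endo,exo-2,6-bis(3,4,5-trimethoxyphenyl)-3,7-dioxabicyclo[3.3.0]octan-8-one | O=C1O[C@H](c2cc(OC)c(OC)c(OC)c2)[C@H]2CO[C@@H](c3cc(OC)c(OC)c(OC)c3)[C@@H]12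
A3 | alternative 2 | 2-ethenyl-3-(3,4,5-trimethoxyphenyl)-2-{[(triisopropylsilyl)oxy]methyl}oxirane (aryl and vinyl cis) | C=C[C@@]1(CO[Si](C(C)C)(C(C)C)C(C)C)O[C@H]1c1cc(OC)c(OC)c(OC)c1
A4 | alternative 2 | (2S)-2-(3,4,5-trimethoxyphenyl)-3-{[(triisopropylsilyl)oxy]methyl}-2,5-dihydrofuran | CC(C)[Si](C(C)C)(C(C)C)OCC1=CCO[C@H]1c1cc(OC)c(OC)c(OC)c1
A5 | alternative 3 | dimethyl trans-2-(3,4,5-trimethoxyphenyl)-3-{[(triisopropylsilyl)oxy]methyl}cyclopropane-1,1-dicarboxylate | COC(=O)C1(C(=O)OC)[C@H](c2cc(OC)c(OC)c(OC)c2)[C@H]1CO[Si](C(C)C)(C(C)C)C(C)C
A6 | alternative 3 | formaldehyde | C=O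
A7 | alternative 3 | dimethyl 2,3-cis-2-(3,4,5-trimethoxyphenyl)-3-{[(triisopropylsilyl)oxy]methyl}tetrahydrofuran-4,4-dicarboxylate | COC(=O)C1(C(=O)OC)CO[C@@H](c2cc(OC)c(OC)c(OC)c2)[C@H]1CO[Si](C(C)C)(C(C)C)C(C)C
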